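**Strategy.** The cis-fused α-methylene-γ-butyrolactone and the fourteen-membered carbocycle share the ring-fusion bond C1–C2 (cembrane numbering). Lactone Cα (C15) carries the exocyclic C17H2. The unit C1–C15=C17 is read as the imprint of a terminal allene, C2–O as an aldehyde, and the lactone carbonyl C16 as CO2. Everything rests on one nickel-mediated reductive coupling of a linear, achiral allenyl enal with CO2. It forms C15–C16 and C1–C2, closes both rings and sets both stereocentres, with the allylic acetate already in place. The precursor is a nineteen-carbon chain with three stereodefined trisubstituted alkenes. It comes from geraniol, hexa-1,5-diyne, oxirane and a phosphonoacetate.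

Key step: step 13

Assumption: no precedent on this substrate class gives the sense of induction of the binaphthyl phosphine in step 13. Both enantiomers of the ligand are equally available, and whichever delivers the (1S,2S)-product is taken.

Step 1
Reactants: 1 geraniol
Product: 2 geranyl tert-butyldimethylsilyl ether
Conditions: tBuMe2SiCl, imidazole, CH2Cl2, 0 °C to rt
Reagents that add atoms: tert-butyldimethylsilyl chloride CC(C)(C)[Si](C)(C)Cl
Why: Silyl ether protection of a primary allylic alcohol, which carries the E alkene of geraniol unchanged into C3=C4 of the target.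

Step 2
Reactants: 2 geranyl tert-butyldimethylsilyl ether
Product: 3 (E)-6-(tert-butyldimethylsilyloxy)-4-methylhex-4-enal
Conditions: O3 (1 equiv), CH2Cl2/MeOH, −78 °C; then Me2S, −78 °C to rt
Reagents that add atoms: ozone [O-][O+]=O
Why: Chemoselective ozonolysis with reductive work-up, in which the electron-richer isopropylidene alkene reacts ahead of the 2,3-alkene that the allylic silyloxy group deactivates.

Step 3
Reactants: 4 hexa-1,5-diyne
Product: 5 hexa-1,5-diyn-1-yl(trimethyl)silane
Conditions: nBuLi (1 equiv per 2 equiv of 4), THF, −78 °C; Me3SiCl, −78 °C to rt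
Reagents that add atoms: chlorotrimethylsilane C[Si](C)(C)Cl
Why: Monodeprotonation and C-silylation of a terminal alkyne, with excess volatile diyne favouring the monosilyl compound, masks one alkyne for step 4.

Step 4
Reactants: 5 hexa-1,5-diyn-1-yl(trimethyl)silane; 6 oxirane
Product: 9 (E)-4-methyl-8-(trimethylsilyl)oct-3-en-7-yn-1-ol, via alkenylalane 7 (not isolated), via lithium alanate 8 (not isolated)
Conditions: Me3Al, Cp2ZrCl2 (cat.), CH2Cl2, 0 °C to rt; change of solvent to THF/hexane; nBuLi, −78 to 0 °C; oxirane, 0 °C to rt; aq. HCl
Reagents that add atoms: trimethylaluminium C[Al](C)C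
Why: Negishi zirconium-catalysed carboalumination adds methyl and aluminium syn and regioselectively to the free terminal alkyne (the silylalkyne is inert), and the derived alanate opens oxirane with retention, which fixes the E geometry of the later C11=C12 alkene.

Step 5
Reactants: 9 (E)-4-methyl-8-(trimethylsilyl)oct-3-en-7-yn-1-ol
Product: 10 (E)-(8-iodo-5-methyloct-5-en-1-yn-1-yl)trimethylsilane
Conditions: I2, PPh3, imidazole, CH2Cl2, 0 °C
Reagents that add atoms: iodine II
Why: Appel-type iodination of a primary alcohol by SN2 displacement of the oxyphosphonium ion leaves alkene and silylalkyne untouched.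

Step 6
Reactants: 10 (E)-(8-iodo-5-methyloct-5-en-1-yn-1-yl)trimethylsilane; 11 methyl bis(2,2,2-trifluoroethyl)phosphonoacetate
Product: 12 methyl (E)-2-[bis(2,2,2-trifluoroethoxy)phosphoryl]-6-methyl-10-(trimethylsilyl)dec-5-en-9-ynoate (racemic)
Conditions: NaH, DMF, 0 °C; then 10, rt to 50 °C
Reagents that add atoms: none
Why: Malonate-type SN2 alkylation of the stabilised sodium phosphonoacetate by a primary homoallylic iodide, whose new stereocentre is erased again in step 7.

Step 7
Reactants: 12 alkylated phosphonate; 3 (E)-6-(tert-butyldimethylsilyloxy)-4-methylhex-4-enal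
Product: 13 methyl (2Z,6E)-8-(tert-butyldimethylsilyloxy)-6-methyl-2-[(E)-4-methyl-8-(trimethylsilyl)oct-3-en-7-yn-1-yl]octa-2,6-dienoate
Conditions: KN(SiMe3)2, 18-crown-6, THF, −78 °C
Reagents that add atoms: none
Why: In the Still–Gennari variant of the Horner–Wadsworth–Emmons olefination, fast irreversible elimination from the kinetic adduct of the electron-poor phosphonate places the aldehyde chain cis to the ester and thereby sets the 7Z alkene (the ring chain runs trans across C7=C8).

Step 8
Reactants: 13 Z-enoate
Product: 14 (2Z,6E)-8-(tert-butyldimethylsilyloxy)-6-methyl-2-[(E)-4-methyl-8-(trimethylsilyl)oct-3-en-7-yn-1-yl]octa-2,6-dien-1-ol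
Conditions: iBu2AlH (2.5 equiv), CH2Cl2, −78 °C; aq. potassium sodium tartrate
Reagents that add atoms: none
Why: 1,2-Reduction of the enoate by an aluminium hydride at low temperature gives the allylic alcohol without touching silyl groups or alkene geometry.

Step 9
Reactants: 14 allylic alcohol
Product: 15 acetate of 14
Conditions: Ac2O, pyridine, 4-dimethylaminopyridine (cat.), CH2Cl2, 0 °C to rt
Reagents that add atoms: acetic anhydride CC(=O)OC(C)=O
Why: Nucleophile-catalysed acetylation of the only free hydroxyl installs the acetate of the target.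

Step 10
Reactants: 15 bis-silylated acetate
Product: 16 (2Z,6E)-8-hydroxy-6-methyl-2-[(E)-4-methyloct-3-en-7-yn-1-yl]octa-2,6-dien-1-yl acetate
Conditions: Bu4NF (2.5 equiv), AcOH (2.5 equiv), THF, 0 °C to rt
Reagents that add atoms: none
Why: Fluoride-induced desilylation cleaves the O–Si and the alkynyl C–Si bond in one operation, and buffering with acetic acid protects the acetate from basic cleavage.

Step 11
Reactants: 16 hydroxy alkyne acetate
Product: 18 (2Z,6E)-8-hydroxy-6-methyl-2-[(E)-4-methylnona-3,7,8-trien-1-yl]octa-2,6-dien-1-yl acetate, via propargylamine 17 (not isolated)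
Conditions: (CH2O)n, iPr2NH, CuBr (0.3 equiv), 1,4-dioxane, reflux
Reagents that add atoms: formaldehyde (as paraformaldehyde) C=O
Why: In the Crabbé homologation a copper-catalysed Mannich reaction gives propargylamine 17, which passes a hydride from its N-isopropyl group to the alkyne and expels the imine to leave the terminal allene, with hydroxyl and acetate as spectators.

Step 12
Reactants: 18 allenyl allylic alcohol
Product: 19 (2Z,6E)-6-methyl-2-[(E)-4-methylnona-3,7,8-trien-1-yl]-8-oxoocta-2,6-dien-1-yl acetate
Conditions: MnO2 (excess), CH2Cl2, rt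
Reagents that add atoms: none
Why: Heterogeneous allylic alcohol oxidation under neutral conditions gives the E enal without isomerisation and leaves allene and acetate intact.

Step 13
Reactants: 19 allenyl enal acetate
Product: 23 (1S,2S,3E,7Z,11E)-19-acetoxycembra-3,7,11,15(17)-tetraen-16,2-olide, via nickelalactone 20 (not isolated), via nickel alkoxide carboxylate 21 (not isolated), via hydroxy acid 22 (not isolated)
Conditions: Ni(cod)2 (1.0 equiv), 2-diphenylphosphino-2′-methoxy-1,1′-binaphthyl (2.0 equiv, enantiomer chosen for the configuration of 23), CO2 (1 atm), THF (1 mM in 19), 0 °C to rt; then 1 M HCl, Et2O, 0 °C; pyridinium p-toluenesulfonate (cat.), CH2Cl2, rt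
Reagents that add atoms: carbon dioxide O=C=O
Why: Proposed new method: zerovalent nickel couples CO2 oxidatively with the terminal C=C of the allene so that the central allene carbon takes the carboxyl carbon (C15–C16) and the σ/π-allylnickel carboxylate 20 results, whose substituted terminus adds in SE2′ fashion through a six-membered chair to the tethered enal carbonyl (C1–C2) to give 21, and acid then releases the cis-γ-hydroxy acid 22, which lactonises. The closest known reaction types are the nickel-mediated sequential coupling of terminal allenes, CO2 and aryl aldehydes (intermolecular, achiral) and the closure of medium and large carbocycles by addition of 2-carboalkoxyallylnickel halides to tethered aldehydes; new are the macrocyclic, enal-terminated and ligand-controlled enantioselective version. The fourteen-membered ring closes by a 14-exo-trig 1,2-addition and the lactone by a 5-exo-trig acyl substitution. Relative configuration: nickel and CO2 add to the allene face turned away from the alkyl chain, which places that chain trans to the carboxylate and cis to CH2Ni (Z-crotyl type), so the chair delivers the syn adduct and hence the cis ring fusion; absolute configuration: the two faces of the allylnickel interconvert by rotation in the σ-allyl form bound at CH2, and the monodentate binaphthyl phosphine on nickel, a ligand class that gives high enantioselectivity in nickel-catalysed carboxylative cyclisation of bis-1,3-dienes, discriminates between the two diastereomeric chairs at C1 and C2. The step needs allene over allylic acetate and enal at zerovalent nickel (the allene is by far the best π-acceptor, only one equivalent of nickel is present, and the trisubstituted alkenes and the β,β-disubstituted enal bind poorly), γ- over α-attack of the allyl unit (nickel rests on the unsubstituted CH2), 1,2- over 1,4-addition (blocked β-carbon) and ring closure over oligomerisation (high dilution, persistent allylnickel).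

**Compound list**
1 | geraniol | CC(C)=CCC/C(C)=C/CO | starting material
2 | geranyl tert-butyldimethylsilyl ether | CC(C)=CCC/C(C)=C/CO[Si](C)(C)C(C)(C)C | intermediate
3 | (E)-6-(tert-butyldimethylsilyloxy)-4-methylhex-4-enal | O=CCC/C(C)=C/CO[Si](C)(C)C(C)(C)C | intermediate
4 | hexa-1,5-diyne | C#CCCC#C | starting material
5 | hexa-1,5-diyn-1-yl(trimethyl)silane | C#CCCC#C[Si](C)(C)C | intermediate
6 | oxirane | C1CO1 | starting material
7 | (E)-alkenyldimethylalane from 5 (Al cis to the new methyl) | C[Al](C)/C=C(\C)CCC#C[Si](C)(C)C | intermediate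
8 | lithium butyl(alkenyl)dimethylalanate | [Li+].CCCC[Al-](C)(C)/C=C(\C)CCC#C[Si](C)(C)C | intermediate
9 | (E)-4-methyl-8-(trimethylsilyl)oct-3-en-7-yn-1-ol | OCC/C=C(\C)CCC#C[Si](C)(C)C | intermediate
10 | (E)-(8-iodo-5-methyloct-5-en-1-yn-1-yl)trimethylsilane | ICC/C=C(\C)CCC#C[Si](C)(C)C | intermediate
11 | methyl bis(2,2,2-trifluoroethyl)phosphonoacetate | COC(=O)CP(=O)(OCC(F)(F)F)OCC(F)(F)F | starting material
12 | methyl (E)-2-[bis(2,2,2-trifluoroethoxy)phosphoryl]-6-methyl-10-(trimethylsilyl)dec-5-en-9-ynoate, racemic | COC(=O)C(CC/C=C(\C)CCC#C[Si](C)(C)C)P(=O)(OCC(F)(F)F)OCC(F)(F)F | intermediate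
13 | Z-enoate (2Z,6E; side chain E) | CC(C)(C)[Si](C)(C)OC/C=C(\C)CC/C=C(\C(=O)OC)CC/C=C(\C)CCC#C[Si](C)(C)C | intermediate
14 | allylic alcohol from 13 | CC(C)(C)[Si](C)(C)OC/C=C(\C)CC/C=C(\CO)CC/C=C(\C)CCC#C[Si](C)(C)C | intermediate
15 | acetate of 14 | CC(C)(C)[Si](C)(C)OC/C=C(\C)CC/C=C(\COC(C)=O)CC/C=C(\C)CCC#C[Si](C)(C)C | intermediate
16 | hydroxy alkyne acetate | OC/C=C(\C)CC/C=C(\COC(C)=O)CC/C=C(\C)CCC#C | intermediate
17 | N,N-diisopropylpropargylamine from 16 | OC/C=C(\C)CC/C=C(\COC(C)=O)CC/C=C(\C)CCC#CCN(C(C)C)C(C)C | intermediate
18 | allenyl allylic alcohol acetate | OC/C=C(\C)CC/C=C(\COC(C)=O)CC/C=C(\C)CCC=C=C | intermediate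
19 | allenyl enal acetate | O=C/C=C(\C)CC/C=C(\COC(C)=O)CC/C=C(\C)CCC=C=C | intermediate
20 | five-membered nickelalactone, σ-allyl form, chain cis to CH2Ni (phosphine on nickel not drawn) | O=C/C=C(\C)CC/C=C(\COC(C)=O)CC/C=C(\C)CC/C=C1\C[Ni]OC1=O | intermediate
21 | macrocyclic divalent nickel alkoxide carboxylate (phosphine not drawn) | C=C1C(=O)O[Ni]O[C@H]2/C=C(\C)CC/C=C(\COC(C)=O)CC/C=C(\C)CC[C@@H]12 | intermediate
22 | cis-γ-hydroxy α-methylene acid | O[C@H]1/C=C(\C)CC/C=C(\COC(C)=O)CC/C=C(\C)CC[C@H]1C(=C)C(=O)O | intermediate
23 | (1S,2S,3E,7Z,11E)-19-acetoxycembra-3,7,11,15(17)-tetraen-16,2-olide | C=C1C(=O)O[C@H]2/C=C(\C)CC/C=C(\COC(C)=O)CC/C=C(\C)CC[C@@H]12 | target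

**Step count.** There are 13 steps in total. The longest linear sequence is 11 steps (steps 3 to 13, from hexa-1,5-diyne).

**Steps most likely to fail**

1. **Step 13.**
   - Zerovalent nickel may insert into the allylic acetate before the allene is carboxylated.
   - The allylnickel may oligomerise with aldehydes of other molecules instead of closing the ring.
   - The ligand may discriminate the two chairs too weakly.
   - The fallback sets out from 19 and comes back at 23, and it makes the two bonds in two known steps.
   - First, a copper-catalysed enantioselective borylative coupling of the allene with the tethered aldehyde is run (CuCl, NaOtBu, a chiral bisphosphine, B2pin2, THF, high dilution). It puts boron on the central allene carbon and adds the Z-allylcopper through a chair to the enal. This gives the macrocyclic O-boryl ether F1 and, after aqueous work-up, the syn 2-boryl homoallylic alcohol F2.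
   - Second, oxidative alkoxycarbonylation of the alkenylboronate under divalent palladium (Pd(OAc)2, PPh3, p-benzoquinone, CO 1 atm, THF) inserts the carbonyl carbon and closes the lactone. Allylic acetates persist under this regime.

2. **Step 6.**
   - The weakly nucleophilic phosphonate anion may alkylate sluggishly.
   - A second alkylation or exchange of trifluoroethoxy groups may occur.
   - The bulky α-chain may then erode the geometry control of step 7.
   - The fallback sets out from 11, 3 and 10 and comes back at 13, bypassing 12.
   - Compound 11 is brominated (NaH, N-bromosuccinimide, THF) to the bromophosphonate F3.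
   - Horner–Wadsworth–Emmons reaction of F3 with 3 (KOtBu, 18-crown-6, THF, −78 °C) gives the (E)-α-bromo enoate F4.
   - Iodide 10 is converted into the alkylzinc iodide F5 (Zn, LiCl, THF).
   - Negishi coupling of F5 with F4 (PdCl2(dppf), THF) replaces bromine by the chain with retention of geometry.

3. **Step 2.**
   - Ozone may also attack the 2,3-alkene, which leads to over-cleavage.
   - The fallback sets out from 2 and comes back at 3.
   - Epoxidation with m-chloroperbenzoic acid (CH2Cl2, −20 °C) takes place at the more nucleophilic 6,7-alkene and gives the epoxide F6.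
   - Periodic acid (H5IO6, THF/H2O, 0 °C) then cleaves F6 to the aldehyde.

**Further compounds**
F1 | step 13 | macrocyclic 2-boryl homoallylic O-boryl ether | CC1(C)OB(O[C@H]2/C=C(\C)CC/C=C(\COC(C)=O)CC/C=C(\C)CC[C@H]2C(=C)B2OC(C)(C)C(C)(C)O2)OC1(C)C
F2 | step 13 | macrocyclic syn 2-boryl homoallylic alcohol | O[C@H]1/C=C(\C)CC/C=C(\COC(C)=O)CC/C=C(\C)CC[C@H]1C(=C)B1OC(C)(C)C(C)(C)O1
F3 | step 6 | methyl bromo[bis(2,2,2-trifluoroethoxy)phosphoryl]acetate | COC(=O)C(Br)P(=O)(OCC(F)(F)F)OCC(F)(F)F
F4 | step 6 | methyl (2E,6E)-2-bromo-8-(tert-butyldimethylsilyloxy)-6-methylocta-2,6-dienoate | CC(C)(C)[Si](C)(C)OC/C=C(\C)CC/C=C(\C(=O)OC)Br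
F5 | step 6 | (E)-[4-methyl-8-(trimethylsilyl)oct-3-en-7-yn-1-yl]zinc iodide | I[Zn]CC/C=C(\C)CCC#C[Si](C)(C)C
F6 | step 2 | 6,7-epoxygeranyl tert-butyldimethylsilyl ether (racemic) | CC1(C)OC1CC/C(C)=C/CO[Si](C)(C)C(C)(C)C
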